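East's flask ended with a leftover: 44.9% of the electrophile still stood at 30.0 min, while target had levelled off near 49.4%. An electrophile that remains while target levels off points to the nucleophile as the limiting reagent.

| setting | east | south | summer | winter | autumn | spring |
|---|---|---|---|---|---|---|
| electrophile | 0.20 M | 0.20 M | 0.20 M | 0.20 M | 0.20 M | 0.20 M (fed, over 50.0 min) |
| nucleophile | 0.24 M | 0.24 M | 0.240 M | 0.240 M | 0.240 M (fed, over 50.0 min) | 0.240 M |
| free base | 0.20 M | 0.10 M | 0.200 M | 0.200 M | 0.200 M | 0.200 M |
| remark | run made earlier | run made earlier | one stirred flow tank at steady state, fed with the mixture as stated, mean residence time 50 min | everything together in a closed stirred flask, run for 50 min | a stirred flask in which nucleophile is dosed at a steady rate over 50.0 min without added volume, worked up at 50 min | all but electrophile at the start; electrophile goes in evenly over 50.0 min, the run ends at 50 min |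
| time |  |  |  | 50 min | 50 min | 50 min |

- east (time / min: target / %, electrophile / %): 4.00: 23.9, 74.0; 8.00: 36.3, 61.8; 12.0: 42.7, 56.0; 15.0: 44.7, 51.8; 20.0: 48.1, 48.3; 25.0: 48.9, 45.6; 30.0: 49.4, 44.9
- south (time / min: target / %, electrophile / %): 0.667: 5.2, 94.6; 1.33: 11.8, 88.6; 2.00: 17.8, 82.0; 3.00: 20.7, 78.7; 4.00: 25.2, 74.4; 5.00: 29.1, 69.6

(standard deviation of a reading: 1 percentage point)

- the stated concentrations are those of everything mixed, before any reaction; amounts are the same in each set-up
- the feed brings no volume worth counting
- the earlier runs were made in a closed, stirred flask

1. the set-up with the highest amount of target at the outlet or at the end, in percent of the electrophile put in ("none" if the first two lie within 2 percentage points) (summer / winter / autumn / spring / none)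
2. amount of target at the outlet or at the end, in percent of the electrophile put in, summer
3. amount of target at the outlet or at the end, in percent of the electrophile put in, winter
4. amount of target at the outlet or at the end, in percent of the electrophile put in, autumn
5. amount of target at the outlet or at the end, in percent of the electrophile put in, spring

If east's 0.24 M of nucleophile was indeed spent, then 2.43 is the price: nucleophile spent per target formed. The objection is that the nucleophile may not be gone. East's target slope from 20.0 min to 30.0 min, set against its slope over the first 4.00 min and divided by the electrophile share remaining, leaves 4.85% of the nucleophile, a rough reading, so the price stands to within that share. Free base seems not to enter early on: at 4.00 min, south with 0.10 M holds 25.2% of target and east with 0.20 M holds 23.9%, a gap close to the scatter of 1 percentage point.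

A harder objection is that one curve cannot separate a price per target from a loss by the clock. This reckoning bets on the price, read as a stoichiometry of a whole 2 plus some further loss, and the bet stays unproved. Then spring, fed evenly, has an estimated ceiling of 49.4%, and at full conversion of the feed it would spend its nucleophile in 24.7 min. But fed electrophile does not react at once, and east needed 20.0 min to approach its plateau, so spring should end below the ceiling, near the 44.7% that east held at 15.0 min.

The forecast reads otherwise, that “the nucleophile is being lost in parallel”. It names winter as best, with summer 39.5%, winter 49.5%, autumn 44% and spring 16% (range 11% to 24%). On spring it parts from the reckoning above.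

    electrophile + nucleophile ⇌ acid set free + target (K = 1.07, k = 0.412 M⁻¹ min⁻¹)
    nucleophile + acid set free ⇌ protonated nucleophile, settled at all times (K = 7300 M⁻¹)
    nucleophile + target → over-reaction product (k = 0.0816 M⁻¹ min⁻¹)
    acid set free + free base ⇌ salt of the base (K = 6.60 M⁻¹, k = 0.362 M⁻¹ min⁻¹)

The flasks give summer 39.5%, winter 51.7%, autumn 44.1% and spring 41.8%, so winter leads. In winter, electrophile's forward half-life of 7.0 min is shorter than the 35 min of target going on to over-reaction product, both at charged concentrations. Spring, with 11% of its nucleophile left unbound, paid a price of 2.55. A neighbour of winter charged with 0.80 M of electrophile is reckoned at 12.3% by east's price, and it gives 15.5% with 0.70% of its nucleophile left unbound, a price of 1.92.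

All runs come from a simulation for substances that don't exist; noise was put on by code.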